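The readings were computed with made-up constants; the scatter is artificial.

Whatever Q you charge stays in the balance: it is Q, it is D, or it is something neither reading shows.

| setting | west | north | north-west | alder | maple | larch | birch |
|---|---|---|---|---|---|---|---|
| Q | 0.80 M (in portions, 3) | 0.80 M (in portions, 3) | 0.80 M (in portions, 3) | 0.80 M (in portions, 3) | 0.80 M (in portions, 3) | 0.80 M (in portions, 3) | 0.80 M (in portions, 3) |
| G | 0.98 M | 1.4 M | 1.9 M | 0.800 M | 1.00 M | 1.50 M | 2.50 M |
| remark | run made earlier; portions every 6.0 min | run made earlier; portions every 6.0 min | run made earlier; portions every 6.0 min | the portions of Q follow each other after 6.0 min, the first at the start | the portions of Q follow each other after 6.0 min, the first at the start | the portions of Q follow each other after 6.0 min, the first at the start | the portions of Q follow each other after 6.0 min, the first at the start |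
| time |  |  |  | 30 min | 30 min | 30 min | 30 min |

- west (time / min: D / %, Q / %): 4.00: 9.7, 23.4; 8.00: 15.0, 49.8; 12.0: 20.2, 39.7; 15.0: 29.0, 65.0; 20.0: 34.1, 54.0
- north (time / min: D / %, Q / %): 4.00: 9.2, 22.8; 8.00: 19.5, 43.7; 12.0: 27.5, 33.8; 15.0: 32.1, 55.0; 20.0: 36.6, 42.9
- north-west (time / min: D / %, Q / %): 2.00: 5.5, 27.5; 5.00: 12.8, 17.9; 10.0: 23.8, 30.8; 15.0: 34.8, 47.1; 20.0: 37.7, 35.5

(scatter of a reading: 1 percentage point)

- "hardly changes" means that all values lie within two and a half points (for a concentration: within two and a half percent of the largest)

1. [D] at the end for alder, maple, larch, birch, in this order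
2. the shape of the row from first to last (rises all the way / falls, then rises / falls all the way / hardly changes / rises, then falls)

Take the runs after the last portion is in. Let C be the share of the charge no longer Q. Let W be the gap, the part of C that is not D. Then D = C − W, which makes D an intermediate: it gains with C and loses with W. Both rise with G, so work in powers of ten.

| run | G | C, 20.0 min | W, 20.0 min | W/C, 15.0 min | W/C, 20.0 min |
|---|---|---|---|---|---|
| west | 0.98 M | 46.0% | 11.9% | 0.171 | 0.259 |
| north | 1.4 M | 57.1% | 20.5% | 0.287 | 0.359 |
| north-west | 1.9 M | 64.5% | 26.8% | 0.342 | 0.416 |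

Read down the table. From west to north-west, G gains 0.288 powers of ten, C gains 0.147 and W gains 0.353. These are readings, with their scatter. Hold those slopes fixed and step G a little. D stands still when the two gains, each times its own amount, are equal. That gives the turning share, the W/C at which D stops growing with G: 0.416.

Now read across. West's W/C, a reading taken from two scattered points, climbed by 0.0880 in 5.00 min. Carried straight on to 30 min, my reckoning puts west at 0.433, just above the turning share. W/C grows with G by the difference of the two slopes, so my estimate puts the turn at 0.927 M, between alder and maple. My reckoning gives that turn, not amounts.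

The forecast gives 0.33 M, 0.35 M, 0.33 M and 0.25 M, rises, then falls, and says “D passes through a shallow maximum”. On the shape we agree.

The flask gives 0.284 M, 0.296 M, 0.288 M and 0.212 M: rises, then falls.

    Q + G ⇌ L + D (K = 2.90, k = 0.0730 L mol⁻¹ min⁻¹)
    D + G ⇌ L + Z (K = 20.0, k = 0.0460 L mol⁻¹ min⁻¹)
    Z + G ⇌ L + E (K = 2.30, k = 0.290 L mol⁻¹ min⁻¹)

The row turns at 1.1 M, higher than my 0.927 M. At 30.0 min the gap W is Z plus E. Maple's W/C is 0.330, below the turning share 0.416. Larch's is 0.470, above it, and the turn lies between those two flasks. Birch stands further past it, with W/C at 0.680 and D down to 0.212 M.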